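**Assumption:** the target has no stereocentre and is achiral, so "single enantiomer" needs no stereocontrol. The racemic sp3 centres in 7, 9 and 11 and the E-alkene of 8 are all erased before the target.

**Retrosynthetic overview**
1. Target 15 ⇒ chelation-controlled 5-O-demethylation of catechol 14 ⇒ hydrogenolysis of bis-benzyl ether 13.
2. 13 ⇒ O-methylation of flavonol 12 ⇒ C-3 oxygenation (epoxidation/rearrangement) of flavone 10.
3. 10 ⇒ oxidative ring closure of 2'-hydroxychalcone 8; the pyranone ring C is the only ring built.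
4. 8 ⇒ key C–C bond by intermolecular Claisen–Schmidt aldol condensation of acetophenone 4 (ring A) with aldehyde 6 (ring B).
5. 4 ⇐ 3,4,5-trimethoxyphenol 1; 6 ⇐ 2,3-dihydroxybenzaldehyde 5 (both aromatic rings bought).

**Route**

Step 1
Reactants: 1 3,4,5-trimethoxyphenol
Product: 2 1,2,3,5-tetramethoxybenzene
Conditions: MeI (1.5 eq), K2CO3 (2 eq), acetone, reflux, 12 h
Reagents that add atoms: iodomethane, CI
Why: Williamson ether synthesis (SN2 on MeI) at the only free phenol, so there is no selectivity question.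

Step 2
Reactants: 2 1,2,3,5-tetramethoxybenzene
Product: 4 1-(2-hydroxy-3,4,6-trimethoxyphenyl)ethan-1-one, via 2,3,4,6-tetramethoxyacetophenone 3 (not isolated)
Conditions: AcCl (1.2 eq), AlCl3 (2.5 eq), Et2O, 0 °C → rt, 24 h; ice/2 M HCl
Reagents that add atoms: acetyl chloride, CC(Cl)=O
Why: Friedel–Crafts acylation at the single type of free, doubly activated position, followed by AlCl3-chelate-assisted cleavage of the more crowded ortho-methoxy group (the one flanked by the 3-OMe), gives the hydrogen-bonded ortho-hydroxy ketone; the acyl group deactivates the ring against a second acylation.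

Step 3
Reactants: 5 2,3-dihydroxybenzaldehyde
Product: 6 2,3-bis(benzyloxy)benzaldehyde
Conditions: BnBr (2.3 eq), K2CO3 (3 eq), DMF, 60 °C, 6 h
Reagents that add atoms: benzyl bromide, BrCc1ccccc1
Why: Williamson benzylation of both phenols in a polar aprotic solvent; benzyl ethers survive every later basic and oxidative step and leave by hydrogenolysis.

Step 4
Reactants: 4 1-(2-hydroxy-3,4,6-trimethoxyphenyl)ethan-1-one; 6 2,3-bis(benzyloxy)benzaldehyde
Product: 8 (E)-3-[2,3-bis(benzyloxy)phenyl]-1-(2-hydroxy-3,4,6-trimethoxyphenyl)prop-2-en-1-one, via aldol adduct 7 (not isolated)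
Conditions: 6 (1.1 eq), KOH (50% aq, 10 eq), EtOH, rt, 48 h; then cold 2 M HCl to pH 3
Reagents that add atoms: none
Why: Claisen–Schmidt (crossed aldol) condensation: the methyl ketone enolate adds to the non-enolisable aldehyde and E1cB dehydration of the β-hydroxy ketone gives the conjugated E-enone, with no stereocentre retained.

Step 5
Reactants: 8 (E)-3-[2,3-bis(benzyloxy)phenyl]-1-(2-hydroxy-3,4,6-trimethoxyphenyl)prop-2-en-1-one
Product: 10 2-[2,3-bis(benzyloxy)phenyl]-5,7,8-trimethoxy-4H-chromen-4-one, via flavanone 9 (not isolated)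
Conditions: I2 (0.1 eq), DMSO, 130 °C, 3 h; aq Na2S2O3 work-up
Reagents that add atoms: none
Why: Iodine-catalysed oxidative cyclisation: oxa-Michael closure of the phenol to the flavanone, α-iodination and HI elimination give the flavone, while DMSO re-oxidises HI to I2.

Step 6
Reactants: 10 2-[2,3-bis(benzyloxy)phenyl]-5,7,8-trimethoxy-4H-chromen-4-one
Product: 12 2-[2,3-bis(benzyloxy)phenyl]-3-hydroxy-5,7,8-trimethoxy-4H-chromen-4-one, via flavone 2,3-epoxide 11 (not isolated)
Conditions: DMDO (0.08 M in acetone, 4 eq in portions), CH2Cl2, 0 °C → rt, dark, 24–48 h; evaporate; p-TsOH·H2O (0.1 eq), CH2Cl2, rt, 1 h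
Reagents that add atoms: dimethyldioxirane, CC1(C)OO1
Why: Neutral dioxirane epoxidation of the C2=C3 enol-ether bond, then acid-catalysed epoxide opening at C-2 (oxocarbenium) and loss of H-3, gives the flavonol and erases the epoxide stereocentres.

Step 7
Reactants: 12 2-[2,3-bis(benzyloxy)phenyl]-3-hydroxy-5,7,8-trimethoxy-4H-chromen-4-one
Product: 13 2-[2,3-bis(benzyloxy)phenyl]-3,5,7,8-tetramethoxy-4H-chromen-4-one
Conditions: MeI (3 eq), K2CO3 (3 eq), DMF, 40 °C, 6 h
Reagents that add atoms: iodomethane, CI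
Why: Williamson O-methylation of the acidic 3-hydroxyl, the only free OH in the molecule.

Step 8
Reactants: 13 2-[2,3-bis(benzyloxy)phenyl]-3,5,7,8-tetramethoxy-4H-chromen-4-one
Product: 14 2-(2,3-dihydroxyphenyl)-3,5,7,8-tetramethoxy-4H-chromen-4-one
Conditions: H2 (1 atm), 10% Pd/C, EtOAc/MeOH 1:1, rt, 4 h
Reagents that add atoms: none
Why: Catalytic hydrogenolysis cleaves both benzyl aryl ethers, while the tetrasubstituted chromone C2=C3 bond and the aryl methyl ethers are inert at 1 atm.

Step 9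
Reactants: 14 2-(2,3-dihydroxyphenyl)-3,5,7,8-tetramethoxy-4H-chromen-4-one
Product: 15 5,2',3'-trihydroxy-3,7,8-trimethoxyflavone
Conditions: anhydrous AlCl3 (8 eq), MeCN, rt → 40 °C, HPLC-monitored; then 2 M HCl, 60 °C, 30 min
Reagents that add atoms: none
Why: Chelation-controlled Lewis-acid demethylation: aluminium bridges the 4-carbonyl and the peri 5-OMe in a six-membered chelate, so chloride removes only that methyl and the 3-, 7- and 8-OMe groups stay under these mild conditions.

**Compound list**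
1 | 3,4,5-trimethoxyphenol | COc1cc(O)cc(OC)c1OC | starting material
2 | 1,2,3,5-tetramethoxybenzene | COc1cc(OC)c(OC)c(OC)c1 | intermediate
3 | 1-(2,3,4,6-tetramethoxyphenyl)ethan-1-one (2,3,4,6-tetramethoxyacetophenone) | CC(=O)c1c(OC)cc(OC)c(OC)c1OC | intermediate
4 | 1-(2-hydroxy-3,4,6-trimethoxyphenyl)ethan-1-one | CC(=O)c1c(OC)cc(OC)c(OC)c1O | intermediate
5 | 2,3-dihydroxybenzaldehyde | O=Cc1cccc(O)c1O | starting material
6 | 2,3-bis(benzyloxy)benzaldehyde | O=Cc1cccc(OCc2ccccc2)c1OCc1ccccc1 | intermediate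
7 | 3-[2,3-bis(benzyloxy)phenyl]-3-hydroxy-1-(2-hydroxy-3,4,6-trimethoxyphenyl)propan-1-one (racemic aldol adduct) | COc1cc(OC)c(C(=O)CC(O)c2cccc(OCc3ccccc3)c2OCc2ccccc2)c(O)c1OC | intermediate
8 | (E)-3-[2,3-bis(benzyloxy)phenyl]-1-(2-hydroxy-3,4,6-trimethoxyphenyl)prop-2-en-1-one (chalcone) | COc1cc(OC)c(C(=O)/C=C/c2cccc(OCc3ccccc3)c2OCc2ccccc2)c(O)c1OC | intermediate
9 | 2-[2,3-bis(benzyloxy)phenyl]-5,7,8-trimethoxychroman-4-one (racemic flavanone) | COc1cc(OC)c2c(c1OC)OC(c1cccc(OCc3ccccc3)c1OCc1ccccc1)CC2=O | intermediate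
10 | 2-[2,3-bis(benzyloxy)phenyl]-5,7,8-trimethoxy-4H-chromen-4-one (flavone) | COc1cc(OC)c2c(=O)cc(-c3cccc(OCc4ccccc4)c3OCc3ccccc3)oc2c1OC | intermediate
11 | 2-[2,3-bis(benzyloxy)phenyl]-2,3-epoxy-5,7,8-trimethoxychroman-4-one (racemic flavone 2,3-epoxide) | COc1cc(OC)c2c(c1OC)OC1(c3cccc(OCc4ccccc4)c3OCc3ccccc3)OC1C2=O | intermediate
12 | 2-[2,3-bis(benzyloxy)phenyl]-3-hydroxy-5,7,8-trimethoxy-4H-chromen-4-one (flavonol) | COc1cc(OC)c2c(=O)c(O)c(-c3cccc(OCc4ccccc4)c3OCc3ccccc3)oc2c1OC | intermediate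
13 | 2-[2,3-bis(benzyloxy)phenyl]-3,5,7,8-tetramethoxy-4H-chromen-4-one | COc1cc(OC)c2c(=O)c(OC)c(-c3cccc(OCc4ccccc4)c3OCc3ccccc3)oc2c1OC | intermediate
14 | 2-(2,3-dihydroxyphenyl)-3,5,7,8-tetramethoxy-4H-chromen-4-one | COc1cc(OC)c2c(=O)c(OC)c(-c3cccc(O)c3O)oc2c1OC | intermediate
15 | 5,2',3'-trihydroxy-3,7,8-trimethoxyflavone [2-(2,3-dihydroxyphenyl)-5-hydroxy-3,7,8-trimethoxy-4H-chromen-4-one] | COc1cc(O)c2c(=O)c(OC)c(-c3cccc(O)c3O)oc2c1OC | target

**Step count:** 9 steps in total. The longest linear sequence is 8 steps (1, 2, 4, 5, 6, 7, 8, 9 from 3,4,5-trimethoxyphenol); step 3 is the one-step side branch.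

**Three steps most likely to fail, with fallbacks**

Step 5 (iodine/DMSO ring closure). The risk is HI at 130 °C attacking the 2'-benzyl ether or the 5-OMe, or incomplete oxidation. The fallback sets out from chalcone 8 and comes back at flavone 10, separating ring closure from dehydrogenation. NaOAc in refluxing EtOH isomerises 8 to the flavanone 9, which is isolated this time. DDQ (2.5 eq) in refluxing dioxane then dehydrogenates 9 to 10 by hydride abstraction, with no iodide or strong acid present. This fallback makes no compound that is not already in the list (F0).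

Step 6 (DMDO epoxidation/rearrangement). The risk is slow epoxidation of the hindered C2=C3 bond and competing oxidation of benzylic C–H during long exposure. The fallback sets out from 2 (with a second portion of aldehyde 6) and comes back at 13. It carries the 3-methoxy group in from the ketone, so neither a C-3 oxidation nor step 7 is needed. Friedel–Crafts acylation of 2 with methoxyacetyl chloride/AlCl3 in Et2O forms 2-methoxy-1-(2,3,4,6-tetramethoxyphenyl)ethan-1-one F1 in the flask. Under the same conditions F1 loses its crowded ortho-methyl group to give 1-(2-hydroxy-3,4,6-trimethoxyphenyl)-2-methoxyethan-1-one F2. Claisen–Schmidt condensation of F2 with 6 (KOH, EtOH, rt, or piperidine, EtOH, reflux) passes through the α-methoxy aldol adduct F3 to the (Z)-α-methoxychalcone F4. I2 (cat.)/DMSO at 120 °C (or SeO2 in refluxing isoamyl alcohol) closes F4 through the 3-methoxyflavanone F5 and dehydrogenates it to 13.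

Step 9 (selective 5-O-demethylation). The risk is over-demethylation at 3-OMe or 8-OMe and a sluggish reaction of the aluminium catecholate. The fallback sets out from 13 and comes back at 15, with the order of the two deprotections reversed. BCl3 (1.2 eq, CH2Cl2, −78 → −10 °C, pentamethylbenzene as benzyl-cation trap) is applied to the fully protected flavone 13, whose only chelating site is the 4-C=O/5-OMe pair. This gives 2',3'-bis(benzyloxy)-5-hydroxy-3,7,8-trimethoxyflavone F6. Neutral hydrogenolysis of F6 (H2, Pd/C, EtOAc/MeOH) then gives 15, and any partly debenzylated material converges to 15 in the same operation.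

**Further compounds**
F0 | step 5 | none | none
F1 | step 6 | 2-methoxy-1-(2,3,4,6-tetramethoxyphenyl)ethan-1-one | COCC(=O)c1c(OC)cc(OC)c(OC)c1OC
F2 | step 6 | 1-(2-hydroxy-3,4,6-trimethoxyphenyl)-2-methoxyethan-1-one | COCC(=O)c1c(OC)cc(OC)c(OC)c1O
F3 | step 6 | 3-[2,3-bis(benzyloxy)phenyl]-3-hydroxy-1-(2-hydroxy-3,4,6-trimethoxyphenyl)-2-methoxypropan-1-one (racemic diastereomer mixture) | COc1cc(OC)c(C(=O)C(OC)C(O)c2cccc(OCc3ccccc3)c2OCc2ccccc2)c(O)c1OC
F4 | step 6 | (Z)-3-[2,3-bis(benzyloxy)phenyl]-1-(2-hydroxy-3,4,6-trimethoxyphenyl)-2-methoxyprop-2-en-1-one | COc1cc(OC)c(C(=O)/C(OC)=C/c2cccc(OCc3ccccc3)c2OCc2ccccc2)c(O)c1OC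
F5 | step 6 | 2-[2,3-bis(benzyloxy)phenyl]-3,5,7,8-tetramethoxychroman-4-one (racemic diastereomer mixture) | COc1cc(OC)c2c(c1OC)OC(c1cccc(OCc3ccccc3)c1OCc1ccccc1)C(OC)C2=O
F6 | step 9 | 2-[2,3-bis(benzyloxy)phenyl]-5-hydroxy-3,7,8-trimethoxy-4H-chromen-4-one | COc1cc(O)c2c(=O)c(OC)c(-c3cccc(OCc4ccccc4)c3OCc3ccccc3)oc2c1OC
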